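**Assumption:** the left-hand ring is numbered as a 5,6,7,8-tetrahydrochromone (the target SMILES is 5R,6S,7R,8S), and sugar numbering is kept for the glucose-derived intermediates. Nothing here has been run; all conditions are proposals.

## Retrosynthetic overview

1. Target 27 ⇒ left γ-pyranone annulated last, from acylketene 25 and the bicyclic enol ether 21.
2. 21 ⇒ ring-closing metathesis of diene 20; 20 ⇒ key C8–C8a bond from the acetyl-anion equivalent (1-ethoxyvinyl)lithium 18 and aldehyde 16, which already carries the whole right half. This step sets C8.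
3. 16 ⇒ zinc fragmentation of a 6-iodo thioglycoside made from the bridged levoglucosan 12; C5, C6, C7 of the target are C4, C3, C2 of D-glucose.
4. 12 ⇒ epoxide-relay cascade of catechol chromone 5 with the Černý epoxide 8, which forms both aryl ether bonds and the seven-membered dioxepine.
5. Ring order: right chromone → benzodioxepine → carbocycle (metathesis) → left pyranone.

## Route

Step 1
Reactants: 1 1-(2-hydroxy-4,5-dimethoxyphenyl)ethan-1-one; 2 ethyl 3-phenylpropanoate
Product: 4 6,7-dimethoxy-2-(2-phenylethyl)-4H-chromen-4-one, via aryl 1,3-diketone 3 (not isolated)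
Conditions: NaH, THF, reflux; then conc. HCl, AcOH, 100 °C
Reagents that add atoms: none
Why: Crossed Claisen condensation of the ketone enolate with the ester gives the 1,3-diketone, and acid cyclodehydration of the o-hydroxyaryl diketone closes the chromone; no stereocenter is formed.

Step 2
Reactants: 4 6,7-dimethoxy-2-(2-phenylethyl)-4H-chromen-4-one
Product: 5 6,7-dihydroxy-2-(2-phenylethyl)-4H-chromen-4-one
Conditions: BBr3, CH2Cl2, −78 °C → rt; H2O
Reagents that add atoms: none
Why: Lewis-acid cleavage of both aryl methyl ethers (BBr3 demethylation), which the chromone tolerates; no stereocenter is formed.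

Step 3
Reactants: 6 1,6-anhydro-β-D-glucopyranose (levoglucosan)
Product: 7 1,6-anhydro-2,4-di-O-tosyl-β-D-glucopyranose
Conditions: TsCl (2.2 equiv), pyridine/acetone, 0 °C → rt
Reagents that add atoms: p-toluenesulfonyl chloride, Cc1ccc(cc1)S(Cl)(=O)=O
Why: Selective sulfonylation: the axial 3-OH under the anhydro bridge is the least reactive hydroxyl of levoglucosan, so O-2 and O-4 are tosylated with no change at any stereocenter.

Step 4
Reactants: 7 1,6-anhydro-2,4-di-O-tosyl-β-D-glucopyranose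
Product: 8 1,6:3,4-dianhydro-2-O-tosyl-β-D-galactopyranose
Conditions: NaOMe, MeOH/CHCl3, rt
Reagents that add atoms: none
Why: Intramolecular Williamson epoxide formation: the axial 3-alkoxide displaces the anti-periplanar 4-tosylate with inversion at C4 (galacto epoxide) while the 2-tosylate is kept.

Step 5
Reactants: 8 1,6:3,4-dianhydro-2-O-tosyl-β-D-galactopyranose; 5 6,7-dihydroxy-2-(2-phenylethyl)-4H-chromen-4-one
Product: 12 1,6-anhydro-2,4-O-[4-oxo-2-(2-phenylethyl)-4H-chromene-6,7-diyl]-3-O-triethylsilyl-β-D-glucopyranose (O-2 on chromone C6, O-4 on chromone C7), via C4-aryl ether tosylate 9 (not isolated), via manno epoxide 10 (not isolated), via bridged alcohol 11 (not isolated)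
Conditions: 5 (1.05 equiv), Cs2CO3 (0.55 equiv), DMF, 100 °C; then Cs2CO3 (1.0 equiv), 110 °C; then imidazole, TESCl, 40 °C
Reagents that add atoms: chlorotriethylsilane, CC[Si](Cl)(CC)CC
Why: Proposed new method: one catechol supplies both nucleophiles of an epoxide relay – the first-formed, more acidic 7-phenoxide opens the 3,4-epoxide trans-diaxially at C4, the freed 3-alkoxide displaces the anti-periplanar 2-tosylate to give the 2,3-manno epoxide, and the tethered 6-phenoxide opens it at C2 (7-exo, trans-diaxial), so C4 and C2 are each inverted twice (net gluco, both aryl ethers axial and syn, 3-OH anti) before silylation in the same flask; the closest known chemistry is the stepwise opening of this epoxy tosylate by two external nucleophiles (azide, benzyl oxide, fluoride) and phenoxide opening of epoxides.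

Step 6
Reactants: 12 1,6-anhydro-2,4-O-[4-oxo-2-(2-phenylethyl)-4H-chromene-6,7-diyl]-3-O-triethylsilyl-β-D-glucopyranose
Product: 14 phenyl 2,4-O-[4-oxo-2-(2-phenylethyl)-4H-chromene-6,7-diyl]-1-thio-3-O-triethylsilyl-α-D-glucopyranoside (6-OH free), via 6-O-trimethylsilyl thioglycoside 13 (not isolated)
Conditions: PhSSiMe3, ZnI2, ClCH2CH2Cl, 60 °C; then K2CO3 (cat.), MeOH, 0 °C
Reagents that add atoms: trimethyl(phenylsulfanyl)silane, C[Si](C)(C)Sc1ccccc1
Why: Lewis-acid-promoted thiolysis of the 1,6-anhydro acetal (thioglycoside formation) is irreversible because the thioglycoside is inert to ZnI2, whereas an O-glycoside of this chair-locked sugar would re-close; C1 is drawn inverted (α), but its configuration is irrelevant because it is destroyed in step 8.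

Step 7
Reactants: 14 phenyl 2,4-O-[4-oxo-2-(2-phenylethyl)-4H-chromene-6,7-diyl]-1-thio-3-O-triethylsilyl-α-D-glucopyranoside
Product: 15 phenyl 6-deoxy-6-iodo-2,4-O-[4-oxo-2-(2-phenylethyl)-4H-chromene-6,7-diyl]-1-thio-3-O-triethylsilyl-α-D-glucopyranoside
Conditions: PPh3, I2, imidazole, toluene/MeCN, 60 °C
Reagents that add atoms: iodine, II
Why: Appel-type (Garegg–Samuelsson) iodination of the only free, primary hydroxyl; no stereocenter is touched.

Step 8
Reactants: 15 phenyl 6-deoxy-6-iodo-2,4-O-[4-oxo-2-(2-phenylethyl)-4H-chromene-6,7-diyl]-1-thio-3-O-triethylsilyl-α-D-glucopyranoside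
Product: 16 5,6-dideoxy-2,4-O-[4-oxo-2-(2-phenylethyl)-4H-chromene-6,7-diyl]-3-O-triethylsilyl-aldehydo-D-xylo-hex-5-enose
Conditions: Zn dust (activated), THF/H2O 9:1, ultrasound, 40 °C
Reagents that add atoms: none
Why: Bernet–Vasella reductive fragmentation: zinc inserts into C6–I, β-elimination breaks C5–O5 and the hemithioacetal alkoxide collapses to the aldehyde, which removes the C5 oxygen and leaves C2–C4 untouched (thioglycosides are expected to behave like the usual O-glycosides).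

Step 9
Reactants: 16 5,6-dideoxy-2,4-O-[4-oxo-2-(2-phenylethyl)-4H-chromene-6,7-diyl]-3-O-triethylsilyl-aldehydo-D-xylo-hex-5-enose; 17 ethyl vinyl ether
Product: 20 2-ethoxy-4,6-[[4-oxo-2-(2-phenylethyl)-4H-chromene-6,7-diyl]bis(oxy)]-3,5-bis(triethylsilyloxy)octa-1,7-diene (C3 = target C8, threo to C4), via (1-ethoxyvinyl)lithium 18 (not isolated), via C8 alcohol 19 (not isolated)
Conditions: 17, t-BuLi, THF, −78 → 0 °C; then 16·MgBr2·OEt2 (3 equiv), CH2Cl2/THF, −78 °C; then TESCl, imidazole, DMAP, −78 °C → rt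
Reagents that add atoms: chlorotriethylsilane, CC[Si](Cl)(CC)CC
Why: The 1-ethoxyvinyl metal is an acetyl-anion equivalent, so its 1,2-addition joins aldehyde carbon C8 to the future enol-ether carbon C8a, two carbons that are both carbonyl-type electrophiles in normal polarity; magnesium held by the aldehyde oxygen, the α-aryl ether oxygen and the neighbouring catechol oxygen (Cram chelate, β-oxygen silylated and non-chelating) exposes the face next to H-7 and should give the 7,8-threo (8S) alkoxide, which is silylated in the same flask.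

Step 10
Reactants: 20 2-ethoxy-4,6-[[4-oxo-2-(2-phenylethyl)-4H-chromene-6,7-diyl]bis(oxy)]-3,5-bis(triethylsilyloxy)octa-1,7-diene
Product: 21 1-ethoxy-3,5-[[4-oxo-2-(2-phenylethyl)-4H-chromene-7,6-diyl]bis(oxy)]-4,6-bis(triethylsilyloxy)cyclohex-1-ene (ring carbons 1–6 = target C8a, C4a, C5, C6, C7, C8; configuration as in the target)
Conditions: second-generation Grubbs catalyst RuCl2(=CHPh)(PCy3)(H2IMes) (10 mol %), 1,4-benzoquinone (20 mol %), toluene, 80 °C
Reagents that add atoms: none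
Why: Ring-closing metathesis of the 1,1-disubstituted enol ether with the cis-disposed vinyl arm on the dioxepine closes the six-membered carbocycle and delivers the C8a=C4a enol ether regiospecifically with loss of ethene; no stereocenter changes.

Step 11
Reactants: 22 2,2,6-trimethyl-4H-1,3-dioxin-4-one; 23 1-(bromomethyl)-4-methoxybenzene
Product: 24 6-[2-(4-methoxyphenyl)ethyl]-2,2-dimethyl-4H-1,3-dioxin-4-one
Conditions: LiN(i-Pr)2, THF/DMPU, −78 °C; then 23, −78 → 0 °C
Reagents that add atoms: none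
Why: Vinylogous (γ) alkylation of the dioxinone lithium dienolate with a benzylic bromide; no stereocenter is formed.

Step 12
Reactants: 21 1-ethoxy-3,5-[[4-oxo-2-(2-phenylethyl)-4H-chromene-7,6-diyl]bis(oxy)]-4,6-bis(triethylsilyloxy)cyclohex-1-ene; 24 6-[2-(4-methoxyphenyl)ethyl]-2,2-dimethyl-4H-1,3-dioxin-4-one
Product: 27 (+)-4'-methoxyaquisinenone G, via acylketene 25 (not isolated), via ethoxy dihydropyranone 26 (not isolated)
Conditions: 24 (3 equiv, slow addition), toluene, 110 °C; then 1 M HCl, THF, rt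
Reagents that add atoms: none
Why: Retro-hetero-Diels–Alder of the dioxinone releases the acylketene, which adds to the enol ether (C4a to the ketene carbon, acyl oxygen to C8a; hetero-Diels–Alder), and acid then ionises the ketal-type C8a–OEt to aromatise to the γ-pyranone and removes both silyl ethers; the two transient centres C4a/C8a are erased and C5–C8 are untouched.

## Compound list

1 | 1-(2-hydroxy-4,5-dimethoxyphenyl)ethan-1-one | CC(=O)c1cc(OC)c(OC)cc1O | starting material
2 | ethyl 3-phenylpropanoate | CCOC(=O)CCc1ccccc1 | starting material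
3 | 1-(2-hydroxy-4,5-dimethoxyphenyl)-5-phenylpentane-1,3-dione | COc1cc(O)c(cc1OC)C(=O)CC(=O)CCc1ccccc1 | intermediate (not isolated)
4 | 6,7-dimethoxy-2-(2-phenylethyl)-4H-chromen-4-one | COc1cc2oc(CCc3ccccc3)cc(=O)c2cc1OC | intermediate
5 | 6,7-dihydroxy-2-(2-phenylethyl)-4H-chromen-4-one | Oc1cc2oc(CCc3ccccc3)cc(=O)c2cc1O | intermediate
6 | 1,6-anhydro-β-D-glucopyranose (levoglucosan) | [C@@H]12OC[C@@H](O1)[C@@H](O)[C@H](O)[C@H]2O | starting material
7 | 1,6-anhydro-2,4-di-O-tosyl-β-D-glucopyranose | [C@@H]12OC[C@@H](O1)[C@@H](OS(=O)(=O)c1ccc(C)cc1)[C@H](O)[C@H]2OS(=O)(=O)c1ccc(C)cc1 | intermediate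
8 | 1,6:3,4-dianhydro-2-O-tosyl-β-D-galactopyranose | [C@@H]12OC[C@@H](O1)[C@@H]1O[C@@H]1[C@H]2OS(=O)(=O)c1ccc(C)cc1 | intermediate
9 | 1,6-anhydro-4-O-[6-hydroxy-4-oxo-2-(2-phenylethyl)-4H-chromen-7-yl]-2-O-tosyl-β-D-glucopyranose | [C@@H]12OC[C@@H](O1)[C@@H](Oc1cc3oc(CCc4ccccc4)cc(=O)c3cc1O)[C@H](O)[C@H]2OS(=O)(=O)c1ccc(C)cc1 | intermediate (not isolated)
10 | 1,6:2,3-dianhydro-4-O-[6-hydroxy-4-oxo-2-(2-phenylethyl)-4H-chromen-7-yl]-β-D-mannopyranose | [C@@H]12OC[C@@H](O1)[C@@H](Oc1cc3oc(CCc4ccccc4)cc(=O)c3cc1O)[C@@H]1O[C@H]21 | intermediate (not isolated)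
11 | 1,6-anhydro-2,4-O-[4-oxo-2-(2-phenylethyl)-4H-chromene-6,7-diyl]-β-D-glucopyranose (O-2 on chromone C6, O-4 on C7, 3-OH free) | [C@@H]12OC[C@@H](O1)[C@@H](Oc1cc3oc(CCc4ccccc4)cc(=O)c3cc1O5)[C@H](O)[C@H]25 | intermediate (not isolated)
12 | 3-O-triethylsilyl ether of 11 | [C@@H]12OC[C@@H](O1)[C@@H](Oc1cc3oc(CCc4ccccc4)cc(=O)c3cc1O5)[C@H](O[Si](CC)(CC)CC)[C@H]25 | intermediate
13 | phenyl 2,4-O-[4-oxo-2-(2-phenylethyl)-4H-chromene-6,7-diyl]-1-thio-3-O-triethylsilyl-6-O-trimethylsilyl-α-D-glucopyranoside | c1ccccc1S[C@H]1O[C@H](CO[Si](C)(C)C)[C@@H](Oc2cc3oc(CCc4ccccc4)cc(=O)c3cc2O5)[C@H](O[Si](CC)(CC)CC)[C@H]15 | intermediate (not isolated)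
14 | phenyl 2,4-O-[4-oxo-2-(2-phenylethyl)-4H-chromene-6,7-diyl]-1-thio-3-O-triethylsilyl-α-D-glucopyranoside | c1ccccc1S[C@H]1O[C@H](CO)[C@@H](Oc2cc3oc(CCc4ccccc4)cc(=O)c3cc2O5)[C@H](O[Si](CC)(CC)CC)[C@H]15 | intermediate
15 | 6-deoxy-6-iodo analogue of 14 | c1ccccc1S[C@H]1O[C@H](CI)[C@@H](Oc2cc3oc(CCc4ccccc4)cc(=O)c3cc2O5)[C@H](O[Si](CC)(CC)CC)[C@H]15 | intermediate
16 | 5,6-dideoxy-2,4-O-[4-oxo-2-(2-phenylethyl)-4H-chromene-6,7-diyl]-3-O-triethylsilyl-aldehydo-D-xylo-hex-5-enose | C=C[C@@H](Oc1cc2oc(CCc3ccccc3)cc(=O)c2cc1O4)[C@H](O[Si](CC)(CC)CC)[C@@H]4C=O | intermediate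
17 | ethyl vinyl ether | C=COCC | starting material
18 | (1-ethoxyvinyl)lithium | [Li]C(=C)OCC | intermediate (not isolated)
19 | 2-ethoxy-4,6-[[4-oxo-2-(2-phenylethyl)-4H-chromene-6,7-diyl]bis(oxy)]-5-(triethylsilyloxy)octa-1,7-dien-3-ol (C3 = target C8, threo to C4) | C=C[C@@H](Oc1cc2oc(CCc3ccccc3)cc(=O)c2cc1O4)[C@H](O[Si](CC)(CC)CC)[C@@H]4[C@H](O)C(=C)OCC | intermediate (not isolated)
20 | 3-O-triethylsilyl ether of 19 | C=C[C@@H](Oc1cc2oc(CCc3ccccc3)cc(=O)c2cc1O4)[C@H](O[Si](CC)(CC)CC)[C@@H]4[C@H](O[Si](CC)(CC)CC)C(=C)OCC | intermediate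
21 | 1-ethoxy-3,5-[[4-oxo-2-(2-phenylethyl)-4H-chromene-7,6-diyl]bis(oxy)]-4,6-bis(triethylsilyloxy)cyclohex-1-ene | CCOC1=C[C@@H](Oc2cc3oc(CCc4ccccc4)cc(=O)c3cc2O5)[C@H](O[Si](CC)(CC)CC)[C@@H]5[C@@H]1O[Si](CC)(CC)CC | intermediate
22 | 2,2,6-trimethyl-4H-1,3-dioxin-4-one | CC1=CC(=O)OC(C)(C)O1 | starting material
23 | 1-(bromomethyl)-4-methoxybenzene | COc1ccc(CBr)cc1 | starting material
24 | 6-[2-(4-methoxyphenyl)ethyl]-2,2-dimethyl-4H-1,3-dioxin-4-one | COc1ccc(CCC2=CC(=O)OC(C)(C)O2)cc1 | intermediate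
25 | 5-(4-methoxyphenyl)-3-oxopent-1-en-1-one (acylketene) | COc1ccc(CCC(=O)C=C=O)cc1 | intermediate (not isolated)
26 | 8a-ethoxy-4a,8a-dihydro bis(triethylsilyl) precursor of 27 (cis ring fusion, addition on the face opposite the two silyloxy groups; the other face gives the same final product) | COc1ccc(CCC2=CC(=O)[C@H]3[C@@H](Oc4cc5oc(CCc6ccccc6)cc(=O)c5cc4O7)[C@H](O[Si](CC)(CC)CC)[C@@H]7[C@H](O[Si](CC)(CC)CC)[C@@]3(OCC)O2)cc1 | intermediate (not isolated)
27 | (+)-4'-methoxyaquisinenone G | COc1ccc(CCc2cc(=O)c3c(o2)[C@@H](O)[C@@H]2Oc4cc5c(=O)cc(CCc6ccccc6)oc5cc4O[C@H]3[C@@H]2O)cc1 | target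

## Step count and risk

Total steps: 12. Longest linear sequence: 9 steps (6 → 27 through steps 3–10 and 12; the branch from 1 through steps 1, 2, 5–10 and 12 is equally long).

**Most likely to fail, first: step 9.** Non-chelated (Felkin–Anh) addition to this α-aryloxy aldehyde favours the unwanted 7,8-erythro alcohol, so the step depends on an aryl ether oxygen chelating magnesium; the reagent could also attack the chromone. The fallback abandons stereocontrol in the C–C bond formation and sets C8 by hydride delivery instead. Starting from 16, 18 is added without MgBr2 to give mainly the C3-epimeric alcohol 8-epi-19 F1 together with 19. The mixture is oxidised (Dess–Martin periodinane, NaHCO3, CH2Cl2) to 2-ethoxy-4,6-[[4-oxo-2-(2-phenylethyl)-4H-chromene-6,7-diyl]bis(oxy)]-5-(triethylsilyloxy)octa-1,7-dien-3-one F2. Luche reduction (NaBH4, CeCl3·7H2O, MeOH, −78 °C) then proceeds under Felkin–Anh control with the aryloxy group anti to hydride, which for the ketone gives the threo alcohol 19. Silylation (TESCl, imidazole) rejoins the route at 20, at the cost of two extra steps.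

**Second: step 5.** The chromone 7-phenoxide is a weak nucleophile toward a sluggish epoxide, and the regiochemistry rests on mono-deprotonation. The fallback builds the bridge at the acetophenone stage and the chromone afterwards. Starting from 1, BBr3 gives 1-(2,4,5-trihydroxyphenyl)ethan-1-one F3. Its 4-phenoxide (para to the acetyl group; the 2-OH is tied up in a hydrogen bond to the ketone) opens 8 at C4, and the 5-phenoxide closes onto the relayed 2,3-epoxide under the same Cs2CO3/DMF conditions to give 1,6-anhydro-2,4-O-(4-acetyl-5-hydroxy-1,2-phenylene)-β-D-glucopyranose F4. Claisen condensation with 2 (LiN(SiMe3)2, THF) gives the 1-aryl-5-phenylpentane-1,3-dione F5, and HCl/AcOH cyclodehydration returns to 11, which is silylated to 12 as in step 5.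

**Third: step 12.** The enol ether is trisubstituted and flanked by two silyloxy groups and the arylene bridge, so the acylketene may dimerise before it is trapped. The fallback replaces the cycloaddition by C-acylation followed by cyclisation. Starting from 23, alkylation of lithiated 1-(trimethylsilyl)propyne gives [4-(4-methoxyphenyl)but-1-yn-1-yl]trimethylsilane F6. CsF/CO2 in DMSO gives 5-(4-methoxyphenyl)pent-2-ynoic acid F7, and oxalyl chloride with catalytic DMF gives 5-(4-methoxyphenyl)pent-2-ynoyl chloride F8. F8 acylates enol ether 21 at C4a (pyridine, CH2Cl2) to give the 2-alkynoyl-1-ethoxycyclohexene F9. Aqueous HCl in THF then hydrolyses the vinylogous ester, closes the γ-pyranone by 6-endo oxa-Michael addition and removes both silyl groups, arriving at 27.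

## Further compounds

F1 | step 9 | 8-epi-19, 2-ethoxy-4,6-[[4-oxo-2-(2-phenylethyl)-4H-chromene-6,7-diyl]bis(oxy)]-5-(triethylsilyloxy)octa-1,7-dien-3-ol (C3 erythro to C4) | C=C[C@@H](Oc1cc2oc(CCc3ccccc3)cc(=O)c2cc1O4)[C@H](O[Si](CC)(CC)CC)[C@@H]4[C@@H](O)C(=C)OCC
F2 | step 9 | 2-ethoxy-4,6-[[4-oxo-2-(2-phenylethyl)-4H-chromene-6,7-diyl]bis(oxy)]-5-(triethylsilyloxy)octa-1,7-dien-3-one | C=C[C@@H](Oc1cc2oc(CCc3ccccc3)cc(=O)c2cc1O4)[C@H](O[Si](CC)(CC)CC)[C@@H]4C(=O)C(=C)OCC
F3 | step 5 | 1-(2,4,5-trihydroxyphenyl)ethan-1-one | CC(=O)c1cc(O)c(O)cc1O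
F4 | step 5 | 1,6-anhydro-2,4-O-(4-acetyl-5-hydroxy-1,2-phenylene)-β-D-glucopyranose (O-4 para to acetyl) | [C@@H]12OC[C@@H](O1)[C@@H](Oc1cc(O)c(C(C)=O)cc1O5)[C@H](O)[C@H]25
F5 | step 5 | 1,6-anhydro-2,4-O-[5-hydroxy-4-(3-oxo-5-phenylpentanoyl)-1,2-phenylene]-β-D-glucopyranose | [C@@H]12OC[C@@H](O1)[C@@H](Oc1cc(O)c(C(=O)CC(=O)CCc3ccccc3)cc1O5)[C@H](O)[C@H]25
F6 | step 12 | [4-(4-methoxyphenyl)but-1-yn-1-yl]trimethylsilane | COc1ccc(CCC#C[Si](C)(C)C)cc1
F7 | step 12 | 5-(4-methoxyphenyl)pent-2-ynoic acid | COc1ccc(CCC#CC(=O)O)cc1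
F8 | step 12 | 5-(4-methoxyphenyl)pent-2-ynoyl chloride | COc1ccc(CCC#CC(=O)Cl)cc1
F9 | step 12 | 1-ethoxy-2-[5-(4-methoxyphenyl)pent-2-ynoyl]-3,5-[[4-oxo-2-(2-phenylethyl)-4H-chromene-7,6-diyl]bis(oxy)]-4,6-bis(triethylsilyloxy)cyclohex-1-ene | CCOC1=C(C(=O)C#CCCc2ccc(OC)cc2)[C@@H](Oc2cc3oc(CCc4ccccc4)cc(=O)c3cc2O5)[C@H](O[Si](CC)(CC)CC)[C@@H]5[C@@H]1O[Si](CC)(CC)CC
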